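**Retrosynthetic overview**
- Glyinflanin D (16) is an isomer of aryl ester 12. One flask undoes two things: the C(=O)–CH2 bond of the 1,3-diketone (Baker–Venkataraman O-to-C aroyl shift), and ring D, the pyran ring on the non-hydroxylated benzene ring C (bonds C4–C4a and O1–C2; propargyl Claisen/[1,5]-H/oxa-6π cascade of a 1,1-dimethylpropargyl ether).
- Enabling feature: in ring C, O1 stands para to the C6 carbonyl, its two ortho carbons (later C4a and C8) are equivalent, and C2 is a gem-dimethyl carbon. In ring A, the 7-OH lies ortho to the other carbonyl, so it can hold the ring C acyl group as an ester until ring D is closed.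
- Ester 12 comes from acid 11 (methyl 4-hydroxybenzoate plus 3-chloro-3-methylbut-1-yne) and eupatoriochromene 8.
- The linear fusion of ring B in 8 is set by the same cascade on 2,4-dihydroxyacetophenone, with C3 blocked by iodine that is removed afterwards.
- Ring order: benzene rings A and C are bought, pyran ring B is closed in step 3, and pyran ring D is closed last in step 8.

Key step: step 8

Remark: the 1,3-diketone is written as the diketo tautomer of the given structure, although it should exist largely as the chelated enol. The target has no stereocentre. The only stereo-element on the way is the Z alkene of the transient o-quinone methides.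

Step 1
Reactants: 1 2,4-dihydroxyacetophenone
Product: 2 1-(2,4-dihydroxy-3-iodophenyl)ethanone
Conditions: I2 (0.4 equiv), HIO3 (0.2 equiv), EtOH–H2O, 35 °C
Reagents that add atoms: iodine (II); iodic acid (OI(=O)=O)
Why: Electrophilic aromatic iodination, in which the electrophilic iodine made from I2 and HIO3 should enter at C3 because this carbon is activated by both flanking hydroxyl groups, while the exact iodine charge guards against the 3,5-diiodide.

Step 2
Reactants: 2 1-(2,4-dihydroxy-3-iodophenyl)ethanone; 3 3-chloro-3-methylbut-1-yne
Product: 4 1-{2-hydroxy-3-iodo-4-[(2-methylbut-3-yn-2-yl)oxy]phenyl}ethanone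
Conditions: K2CO3, KI (cat.), acetone, reflux
Reagents that add atoms: none
Why: Williamson-type etherification with a tertiary propargylic chloride, which should take place only at the free and more acidic 4-OH because the 2-OH is held in a hydrogen bond to the acetyl carbonyl.

Step 3
Reactants: 4 1-{2-hydroxy-3-iodo-4-[(2-methylbut-3-yn-2-yl)oxy]phenyl}ethanone
Product: 7 1-(7-hydroxy-8-iodo-2,2-dimethyl-2H-chromen-6-yl)ethanone, via allenylphenol 5 (not isolated), via o-quinone methide 6 (not isolated)
Conditions: o-xylene, reflux (144 °C), Ar, dark
Reagents that add atoms: none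
Why: Aromatic propargyl Claisen rearrangement followed by [1,5]-hydrogen shift and oxa-6π electrocyclisation, in which the iodine at C3 leaves only C5 open to the [3,3] shift and thereby fixes the linear fusion of ring B.

Step 4
Reactants: 7 1-(7-hydroxy-8-iodo-2,2-dimethyl-2H-chromen-6-yl)ethanone
Product: 8 1-(7-hydroxy-2,2-dimethyl-2H-chromen-6-yl)ethanone (eupatoriochromene)
Conditions: Pd(PPh3)4 (5 mol %), HCO2Na, DMF, 90 °C
Reagents that add atoms: none
Why: Palladium-catalysed transfer hydrodehalogenation, in which oxidative addition of zerovalent palladium into the C–I bond, exchange of iodide for formate, loss of CO2 and reductive elimination of the aryl hydride should remove the blocking group without touching the chromene alkene or the ketone.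

Step 5
Reactants: 9 methyl 4-hydroxybenzoate; 3 3-chloro-3-methylbut-1-yne
Product: 10 methyl 4-[(2-methylbut-3-yn-2-yl)oxy]benzoate
Conditions: K2CO3, KI (cat.), acetone, reflux
Reagents that add atoms: none
Why: Williamson-type etherification of the only hydroxyl group with the tertiary propargylic chloride, a standard entry to aryl 1,1-dimethylpropargyl ethers that stay intact at the temperature of refluxing acetone.

Step 6
Reactants: 10 methyl 4-[(2-methylbut-3-yn-2-yl)oxy]benzoate
Product: 11 4-[(2-methylbut-3-yn-2-yl)oxy]benzoic acid
Conditions: LiOH, THF–MeOH–H2O, rt; then 1 M HCl to pH 3, 0 °C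
Reagents that add atoms: lithium hydroxide ([Li+].[OH-])
Why: Saponification of the methyl ester, which should leave the base-stable propargyl ether untouched, and the cold, brief acidification spares the acid-sensitive tertiary ether.

Step 7
Reactants: 11 4-[(2-methylbut-3-yn-2-yl)oxy]benzoic acid; 8 1-(7-hydroxy-2,2-dimethyl-2H-chromen-6-yl)ethanone
Product: 12 6-acetyl-2,2-dimethyl-2H-chromen-7-yl 4-[(2-methylbut-3-yn-2-yl)oxy]benzoate
Conditions: DCC, DMAP (cat.), CH2Cl2, 0 °C to rt
Reagents that add atoms: none
Why: Steglich esterification, in which carbodiimide activation of 11 and acyl transfer catalysis by DMAP should acylate even the hydrogen-bonded 7-OH of 8 under neutral conditions that spare the alkyne, the tertiary ether and the chromene.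

Step 8
Reactants: 12 6-acetyl-2,2-dimethyl-2H-chromen-7-yl 4-[(2-methylbut-3-yn-2-yl)oxy]benzoate
Product: 16 glyinflanin D, via allenylphenol ester 13 (not isolated), via o-quinone methide ester 14 (not isolated), via bis-chromene ester 15 (not isolated)
Conditions: mesitylene (0.05 M), 165 °C, Ar; cool to 0 °C, add THF, t-BuOK (2.5 equiv), 0 °C to rt; AcOH–H2O quench
Reagents that add atoms: none
Why: Heating sets off the aromatic propargyl Claisen cascade: a [3,3]-sigmatropic shift carries the dimethylpropargyl unit from the ether oxygen to an ortho carbon of ring C as an allene (C4–C4a bond) and enolisation gives allenylphenol 13, a [1,5]-hydrogen shift from the phenol O–H to the central allene carbon gives the Z-configured o-quinone methide 14, and a thermally allowed disrotatory oxa-6π electrocyclisation joins the carbonyl oxygen to the CMe2 terminus (O1–C2 bond) and closes ring D of 15 with rearomatisation of ring C. The closest known reaction type is the thermal conversion of aryl 1,1-dimethylpropargyl ethers into 2,2-dimethyl-2H-chromenes, which the gem-dimethyl group and a para acyl substituent should favour. After cooling, t-BuOK deprotonates the acetyl group of 15 and the enolate attacks the neighbouring aryl ester carbonyl through a six-membered tetrahedral intermediate whose collapse moves the aroyl group from O to C (Baker–Venkataraman rearrangement), so that the C–C bond of the 1,3-diketone and the free 7-OH arise in the same flask. No stereocentre is formed, and the only stereochemical demand, the Z geometry of 14 that places the isobutenyl arm next to the carbonyl oxygen, follows from the suprafacial hydrogen transfer within 13. Regioselectivity is not needed in the [3,3] step because the two carbons ortho to the ether oxygen of ring C are equivalent, and the alkene of ring B, the acetyl group and the ester should be spectators at this temperature. Running the pericyclic stage at the ester level secures chemoselectivity, since no base, no acidic methylene and no free 7-OH are present that could divert 13 to a benzofuran or dehydrate a diketone to a flavone, and the base is added only once ring D is closed.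

**Compound list**
1 | 2,4-dihydroxyacetophenone | CC(=O)c1ccc(O)cc1O | starting material
2 | 1-(2,4-dihydroxy-3-iodophenyl)ethanone | CC(=O)c1ccc(O)c(I)c1O | intermediate
3 | 3-chloro-3-methylbut-1-yne | CC(C)(Cl)C#C | starting material
4 | 1-{2-hydroxy-3-iodo-4-[(2-methylbut-3-yn-2-yl)oxy]phenyl}ethanone | CC(=O)c1ccc(OC(C)(C)C#C)c(I)c1O | intermediate
5 | 1-[2,4-dihydroxy-3-iodo-5-(3-methylbuta-1,2-dien-1-yl)phenyl]ethanone (allenylphenol, not isolated) | CC(=O)c1cc(C=C=C(C)C)c(O)c(I)c1O | intermediate
6 | (6Z)-4-acetyl-3-hydroxy-2-iodo-6-(3-methylbut-2-en-1-ylidene)cyclohexa-2,4-dien-1-one (o-quinone methide, not isolated) | CC(=O)C1=C/C(=C/C=C(C)C)C(=O)C(I)=C1O | intermediate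
7 | 1-(7-hydroxy-8-iodo-2,2-dimethyl-2H-chromen-6-yl)ethanone | CC(=O)c1cc2C=CC(C)(C)Oc2c(I)c1O | intermediate
8 | 1-(7-hydroxy-2,2-dimethyl-2H-chromen-6-yl)ethanone (eupatoriochromene) | CC(=O)c1cc2C=CC(C)(C)Oc2cc1O | intermediate
9 | methyl 4-hydroxybenzoate | COC(=O)c1ccc(O)cc1 | starting material
10 | methyl 4-[(2-methylbut-3-yn-2-yl)oxy]benzoate | COC(=O)c1ccc(OC(C)(C)C#C)cc1 | intermediate
11 | 4-[(2-methylbut-3-yn-2-yl)oxy]benzoic acid | OC(=O)c1ccc(OC(C)(C)C#C)cc1 | intermediate
12 | 6-acetyl-2,2-dimethyl-2H-chromen-7-yl 4-[(2-methylbut-3-yn-2-yl)oxy]benzoate | CC(=O)c1cc2C=CC(C)(C)Oc2cc1OC(=O)c1ccc(OC(C)(C)C#C)cc1 | intermediate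
13 | 6-acetyl-2,2-dimethyl-2H-chromen-7-yl 4-hydroxy-3-(3-methylbuta-1,2-dien-1-yl)benzoate (not isolated) | CC(=O)c1cc2C=CC(C)(C)Oc2cc1OC(=O)c1ccc(O)c(C=C=C(C)C)c1 | intermediate
14 | 6-acetyl-2,2-dimethyl-2H-chromen-7-yl (3Z)-3-(3-methylbut-2-en-1-ylidene)-4-oxocyclohexa-1,5-diene-1-carboxylate (not isolated) | CC(=O)c1cc2C=CC(C)(C)Oc2cc1OC(=O)C1=C/C(=C/C=C(C)C)C(=O)C=C1 | intermediate
15 | 6-acetyl-2,2-dimethyl-2H-chromen-7-yl 2,2-dimethyl-2H-chromene-6-carboxylate (not isolated) | CC(=O)c1cc2C=CC(C)(C)Oc2cc1OC(=O)c1ccc2OC(C)(C)C=Cc2c1 | intermediate
16 | glyinflanin D, 1-(2,2-dimethyl-2H-chromen-6-yl)-3-(7-hydroxy-2,2-dimethyl-2H-chromen-6-yl)propane-1,3-dione | CC1(C)C=Cc2cc(C(=O)CC(=O)c3cc4c(cc3O)OC(C)(C)C=C4)ccc2O1 | target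

Total step count: 8.
Longest linear sequence: 6 (steps 1, 2, 3, 4, 7, 8).

**Three steps most likely to fail**

Risk 1, step 8.
- What may go wrong: long heating may allow acyl scrambling by the transient phenol 13 or oligomerisation of the terminal alkyne. In the second stage, tert-butoxide may cleave the aryl ester of 15 instead of deprotonating the acetyl group.
- Fallback: invert the order and change the ring-closing mechanism.
  - Starting from 12, a Baker–Venkataraman rearrangement with LiHMDS (THF, −78 to 0 °C) should give 1-(7-hydroxy-2,2-dimethyl-2H-chromen-6-yl)-3-{4-[(2-methylbut-3-yn-2-yl)oxy]phenyl}propane-1,3-dione F1.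
  - Ring D is then closed at room temperature by a Ph3PAuNTf2-catalysed 6-endo-dig intramolecular hydroarylation in CH2Cl2. This involves π-activation of the alkyne by monovalent gold, Friedel–Crafts-type attack of an ortho carbon of ring C, and protodeauration.
  - The fallback comes back to the route at 16.

Risk 2, step 3.
- What may go wrong: migration towards the iodine-bearing carbon with expulsion of iodine, or homolysis of the C–I bond at the rearrangement temperature, would erode the linear fusion of ring B.
- Fallback: set the aryl–carbon bond by electrophilic substitution and close ring B by oxidation instead of sigmatropy.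
  - Starting from 1, a BF3·OEt2-mediated Friedel–Crafts prenylation with 2-methylbut-3-en-2-ol in dioxane should give, after separation from the 3-prenyl isomer, 1-[2,4-dihydroxy-5-(3-methylbut-2-en-1-yl)phenyl]ethanone F2.
  - DDQ in refluxing toluene should remove hydride from the benzylic carbon and give (6Z)-4-acetyl-3-hydroxy-6-(3-methylbut-2-en-1-ylidene)cyclohexa-2,4-dien-1-one F3.
  - The oxa-6π closure of F3 can use only the neighbouring 4-oxygen.
  - The fallback comes back to the route at 8 and bypasses steps 1 to 4.

Risk 3, step 2.
- What may go wrong: substitution at a phenoxide flanked by iodine may be outrun by loss of HCl from 3 to the enyne, so conversion stalls.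
- Fallback: omit the ether.
  - Starting from 2, condensation with 3-methylbut-2-enal under ethylenediammonium diacetate catalysis in refluxing xylene should let the free C5 attack the activated aldehyde.
  - Loss of water should give o-quinone methide 6 directly, and electrocyclisation follows.
  - The fallback comes back to the route at 7 and bypasses 4 and the Claisen step. It makes no compound outside the list (F0).

**Further compounds**
F1 | step 8 | 1-(7-hydroxy-2,2-dimethyl-2H-chromen-6-yl)-3-{4-[(2-methylbut-3-yn-2-yl)oxy]phenyl}propane-1,3-dione | CC1(C)C=Cc2cc(C(=O)CC(=O)c3ccc(OC(C)(C)C#C)cc3)c(O)cc2O1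
F2 | step 3 | 1-[2,4-dihydroxy-5-(3-methylbut-2-en-1-yl)phenyl]ethanone | CC(=O)c1cc(CC=C(C)C)c(O)cc1O
F3 | step 3 | (6Z)-4-acetyl-3-hydroxy-6-(3-methylbut-2-en-1-ylidene)cyclohexa-2,4-dien-1-one | CC(=O)C1=C/C(=C/C=C(C)C)C(=O)C=C1O
F0 | step 2 | none | none
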